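E, the limiting reagent of green and red, is the end group I count, since each X spends one E and one D.

| flask | D | E | G | remark | time |
|---|---|---|---|---|---|
| beta | 0.040 M | 0.90 equiv | 3.6 mM | run made earlier |  |
| theta | 0.12 M | 0.90 equiv | 3.6 mM | run made earlier |  |
| green | 0.036 M | 0.900 equiv | 3.60 mM |  | 40 h |
| red | 0.080 M | 0.900 equiv | 3.60 mM |  | 40 h |

| run | time / h | X / % |
|---|---|---|
| beta | 2.00 | 51.5 |
| beta | 5.00 | 60.1 |
| beta | 10.0 | 64.2 |
| beta | 15.0 | 64.0 |
| beta | 20.0 | 63.6 |
| theta | 2.00 | 73.1 |
| theta | 5.00 | 78.0 |
| theta | 10.0 | 78.9 |
| theta | 15.0 | 74.9 |
| theta | 20.0 | 76.5 |

(each reading ± 1 percentage point)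

- each molecule carries two end groups: a chain counts once for every two ends that are left, dead ends included; the units are half of the end groups of the two monomers charged

- which of the two ends with the longer chains by the average number of monomer units in a chain (unreacted monomers counted as chains of one) ("neither" if they lie within 10 %) (green / red / neither)
- average number of monomer units in a chain (unreacted monomers counted as chains of one) at the end, green
- average number of monomer units in a chain (unreacted monomers counted as chains of one) at the end, red

How much of the charged E does not stand as X? On the plateau of beta, taken as the mean of its last 3 readings, charged [E] minus [X] reads 10.4 mM; I call this difference the lost E. Theta has 3.00 times the charge of beta, but its lost E reads 15.9 mM, which is 1.53 times as much.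

What does lost E cost in length? The ends left are the charged [D] plus [E] minus two per X, which equals the charged excess of D plus two per lost E. The length is the charged ends over the ends left.

Which flask wins? Green charges 32.4 mM of E, close to beta, so I give it beta's lost E and reckon a length of 2.80. Red charges 72.0 mM of E, midway between beta and theta, so I take the mean lost E, 13.2 mM, and reckon 4.43. Lost E is then 32.2 % of green's E and 18.3 % of red's, so I commit to red.

The forecast also says red, with 3 for green and 4.25 for red, on the reading “That points to an equilibrium, D + E ⇌ X, rather than simple stalling”. My green lies lower than its figure and my red higher.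

The flask gives red: 2.78 for green and 3.97 for red at 40.0 h.

    D + E ⇌ X + Q (K = 280, k = 21.0 M⁻¹ h⁻¹)
    E + G → Z (k = 76.0 M⁻¹ h⁻¹)
    E → J (k = 0.140 h⁻¹)

In red, the forward step D + E → X + Q alone uses E 7.7 times as fast as E → J at 0.406 h and 3.5 times as fast at 40.0 h, and red's lost E, counted with the 0.541 % of its charge still free, stands at 15.1 mM, which is 21.0 % of that charge. A neighbour flask, like red but with 0.020 M of D, has at 40.0 h a lost E of 8.09 mM, less than the 10.4 mM read on the plateau of beta, yet this is 44.9 % of its charge, and its chains reach 2.09.

The earlier runs and the new flask stem from a simulated flask with constants of no real substance; scatter was added.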